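The geranyl ether is cut between its O-bound CH2 (C1′, on the C5 oxygen of the chroman) and the alkenyl CH (C2′). The key step makes this C(sp3)–C(sp2) bond by Ir/Ni metallaphotoredox decarboxylative vinylation. The aryloxyacetic acid on O5 of the complete (3R)-8-acetyl-3,7-dihydroxy-2,2-dimethylchroman loses CO2 to give an O5-stabilised α-oxy radical. Nickel couples this radical with (E)-1-iodo-2,6-dimethylhepta-1,5-diene, keeping the C2′=C3′ geometry and needing no protecting groups. Because both side-chain alkenes arrive last, C3 is set beforehand by Jacobsen epoxidation of a 2H-chromene and benzylic hydrogenolysis, free of competing olefins.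

Key step: step 9

Remark: the C3 carbinol of the target is read as R from the SMILES. The (R,R)-Mn(salen) catalyst is chosen from the established (R,R) → (3R,4R) correlation for 2,2-dimethyl-2H-chromenes, and the benzylic C–O cleavage does not change the C3 descriptor.

Step 1
Reactants: 1 2′,4′,6′-trihydroxyacetophenone; 2 methyl bromoacetate
Product: 3 methyl 2-(4-acetyl-3,5-dihydroxyphenoxy)acetate
Conditions: 2 (1.0 equiv), K2CO3 (1.05 equiv), acetone, 0 °C → rt
Reagents that add atoms: none
Why: Williamson etherification, in which the 4-OH (para to the acetyl and the only hydroxyl not hydrogen-bonded to the carbonyl) is the most acidic and accessible, so one equivalent of base and bromide should alkylate it selectively.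

Step 2
Reactants: 3 methyl 2-(4-acetyl-3,5-dihydroxyphenoxy)acetate; 4 3-methylbut-2-enal
Product: 6 methyl 2-[(8-acetyl-7-hydroxy-2,2-dimethyl-2H-chromen-5-yl)oxy]acetate, via ortho-quinone methide 5 (not isolated)
Conditions: 4 (1.2 equiv), ethylenediammonium diacetate (10 mol%), xylene, 140 °C
Reagents that add atoms: none
Why: Amine-catalysed Knoevenagel-type condensation at the ring carbon between OH and OCH2 gives 5, which closes by oxa-6π electrocyclisation (formal [3+3] chromene annulation); the two free ring positions of 3 are equivalent and only the hydroxyl ortho to the acetyl can close the pyran, which fixes the 8-acetyl-7-hydroxy-5-alkoxy pattern, with water as the only by-product.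

Step 3
Reactants: 6 methyl 2-[(8-acetyl-7-hydroxy-2,2-dimethyl-2H-chromen-5-yl)oxy]acetate
Product: 7 methyl 2-[(7-acetoxy-8-acetyl-2,2-dimethyl-2H-chromen-5-yl)oxy]acetate
Conditions: Ac2O, Et3N, DMAP (cat.), CH2Cl2, rt
Reagents that add atoms: acetic anhydride CC(=O)OC(C)=O
Why: DMAP-catalysed acetylation of the single phenol masks the oxidisable, metal-binding C7–OH and blocks para-quinone methide formation from the later epoxide, and the acetate is removed in step 6 together with the methyl ester at no extra cost.

Step 4
Reactants: 7 methyl 2-[(7-acetoxy-8-acetyl-2,2-dimethyl-2H-chromen-5-yl)oxy]acetate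
Product: 8 methyl 2-{[(3R,4R)-7-acetoxy-8-acetyl-3,4-epoxy-2,2-dimethyl-3,4-dihydro-2H-chromen-5-yl]oxy}acetate (cis-fused oxirane)
Conditions: (R,R)-Jacobsen Mn(salen)Cl (5 mol%), mCPBA (2 equiv), NMO (5 equiv), CH2Cl2, −78 °C; basic work-up, used crude
Reagents that add atoms: mCPBA OOC(=O)c1cccc(Cl)c1
Why: Jacobsen–Katsuki epoxidation, for which cis-olefins of 2,2-dimethyl-2H-chromenes are the model substrate class; the (R,R)-salen Mn(V)-oxo species should deliver oxygen to the face that gives the (3R,4R)-epoxide and thereby set C3, while the anhydrous low-temperature protocol avoids ring chlorination and ester hydrolysis.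

Step 5
Reactants: 8 methyl 2-{[(3R,4R)-7-acetoxy-8-acetyl-3,4-epoxy-2,2-dimethyl-3,4-dihydro-2H-chromen-5-yl]oxy}acetate
Product: 9 methyl 2-{[(3R)-7-acetoxy-8-acetyl-3-hydroxy-2,2-dimethyl-3,4-dihydro-2H-chromen-5-yl]oxy}acetate
Conditions: H2 (1 atm), 10% Pd/C, EtOAc, Et3N (trace), rt
Reagents that add atoms: none
Why: Heterogeneous hydrogenolysis cleaves only the benzylic C4–O bond of the aryl epoxide, so the C3–O bond and its R configuration are retained; no alkene is present at this stage and the hindered di-ortho-substituted aryl ketone should react far more slowly.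

Step 6
Reactants: 9 methyl 2-{[(3R)-7-acetoxy-8-acetyl-3-hydroxy-2,2-dimethyl-3,4-dihydro-2H-chromen-5-yl]oxy}acetate
Product: 10 2-{[(3R)-8-acetyl-3,7-dihydroxy-2,2-dimethyl-3,4-dihydro-2H-chromen-5-yl]oxy}acetic acid
Conditions: LiOH·H2O (4 equiv), THF/H2O, 0 °C → rt; then 1 M HCl to pH 2–3
Reagents that add atoms: lithium hydroxide [Li+].[OH-]
Why: Saponification cleaves the methyl ester and the aryl acetate in one operation, and the tertiary alkyl aryl ether, the carbinol stereocentre and the ketone are inert to aqueous hydroxide.

Step 7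
Reactants: 11 5-bromo-2-methylpent-2-ene; 12 lithium acetylide–ethylenediamine complex
Product: 13 6-methylhept-5-en-1-yne
Conditions: DMSO, 10 °C → rt
Reagents that add atoms: none
Why: SN2 alkylation of lithium acetylide with a primary bromide in a dipolar aprotic solvent, with the trisubstituted alkene as a spectator.

Step 8
Reactants: 13 6-methylhept-5-en-1-yne
Product: 15 (E)-1-iodo-2,6-dimethylhepta-1,5-diene, via alkenylalane 14 (not isolated)
Conditions: Me3Al (2 equiv), Cp2ZrCl2 (20 mol%), CH2Cl2, 0 °C → rt; then I2, THF, −30 → 0 °C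
Reagents that add atoms: trimethylaluminium C[Al](C)C; iodine II
Why: Negishi zirconium-catalysed methylalumination adds Me and Al syn across the terminal alkyne with Al on the terminal carbon to give 14, and iodinolysis of the C–Al bond proceeds with retention, which fixes the E geometry; the trisubstituted alkene is not carbometalated.

Step 9
Reactants: 10 2-{[(3R)-8-acetyl-3,7-dihydroxy-2,2-dimethyl-3,4-dihydro-2H-chromen-5-yl]oxy}acetic acid; 15 (E)-1-iodo-2,6-dimethylhepta-1,5-diene
Product: 16 1-[(3R)-5-{[(2E)-3,7-dimethylocta-2,6-dien-1-yl]oxy}-3,7-dihydroxy-2,2-dimethyl-3,4-dihydro-2H-chromen-8-yl]ethan-1-one (target)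
Conditions: Ir[dF(CF3)ppy]2(dtbbpy)PF6 (1 mol%), NiCl2·glyme (5 mol%), dtbbpy (5 mol%), DBU (1.1 equiv), 15 (1.5 equiv), degassed DMSO, blue LEDs, 25 °C
Reagents that add atoms: none
Why: DBU (about one equivalent) ionises only the carboxylic acid of 10, the excited Ir(III) photocatalyst oxidises this carboxylate, and loss of CO2 leaves the primary α-aryloxymethyl radical at the OCH2 carbon, stabilised by the lone pair of the C5 oxygen. In parallel Ni(0)/dtbbpy inserts into the C–I bond of 15 with retention of the E geometry, captures the radical and reductively eliminates the CH2–CH= bond from Ni(III), after which Ir(II) returns Ni(I) to Ni(0). The closest known reaction type is the metallaphotoredox decarboxylative vinylation of α-oxy carboxylic acids with vinyl halides (decarboxylative C(sp3)–C(sp2) cross-coupling). No ring is closed and no stereocentre is formed: C3 is remote and untouched, and the E-C2′=C3′ geometry is the one fixed in step 8. The step needs chemoselective oxidation of the carboxylate in the presence of the C7 phenol, the C3 alcohol and the aryl ketone; the higher acidity of the acid, the hydrogen bond of C7–OH to the C8 acetyl and the inertness of alcohol and ketone in this redox window should secure it, and the unconjugated product alkenes are not sensitised by the photocatalyst.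

Compound list
1 | 2′,4′,6′-trihydroxyacetophenone (phloroacetophenone) | CC(=O)c1c(O)cc(O)cc1O | starting material
2 | methyl bromoacetate | COC(=O)CBr | starting material
3 | methyl 2-(4-acetyl-3,5-dihydroxyphenoxy)acetate | CC(=O)c1c(O)cc(OCC(=O)OC)cc1O | intermediate
4 | 3-methylbut-2-enal (prenal) | CC(C)=CC=O | starting material
5 | methyl 2-{[4-acetyl-3-hydroxy-6-(3-methylbut-2-en-1-ylidene)-5-oxocyclohexa-1,3-dien-1-yl]oxy}acetate (ortho-quinone methide, dienyl arm cis to the ring carbonyl) | CC(=O)C1=C(O)C=C(OCC(=O)OC)/C(=C/C=C(C)C)C1=O | intermediate (not isolated)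
6 | methyl 2-[(8-acetyl-7-hydroxy-2,2-dimethyl-2H-chromen-5-yl)oxy]acetate | CC(=O)c1c(O)cc(OCC(=O)OC)c2c1OC(C)(C)C=C2 | intermediate
7 | methyl 2-[(7-acetoxy-8-acetyl-2,2-dimethyl-2H-chromen-5-yl)oxy]acetate | CC(=O)c1c(OC(C)=O)cc(OCC(=O)OC)c2c1OC(C)(C)C=C2 | intermediate
8 | methyl 2-{[(3R,4R)-7-acetoxy-8-acetyl-3,4-epoxy-2,2-dimethyl-3,4-dihydro-2H-chromen-5-yl]oxy}acetate | CC(=O)c1c(OC(C)=O)cc(OCC(=O)OC)c2c1OC(C)(C)[C@@H]3O[C@@H]32 | intermediate
9 | methyl 2-{[(3R)-7-acetoxy-8-acetyl-3-hydroxy-2,2-dimethyl-3,4-dihydro-2H-chromen-5-yl]oxy}acetate | CC(=O)c1c(OC(C)=O)cc(OCC(=O)OC)c2c1OC(C)(C)[C@H](O)C2 | intermediate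
10 | 2-{[(3R)-8-acetyl-3,7-dihydroxy-2,2-dimethyl-3,4-dihydro-2H-chromen-5-yl]oxy}acetic acid | CC(=O)c1c(O)cc(OCC(=O)O)c2c1OC(C)(C)[C@H](O)C2 | intermediate
11 | 5-bromo-2-methylpent-2-ene | CC(C)=CCCBr | starting material
12 | lithium acetylide–ethylenediamine complex | [Li+].[C-]#C.NCCN | starting material
13 | 6-methylhept-5-en-1-yne | C#CCCC=C(C)C | intermediate
14 | [(1E)-2,6-dimethylhepta-1,5-dien-1-yl]dimethylalane | C[Al](C)/C=C(\C)CCC=C(C)C | intermediate (not isolated)
15 | (E)-1-iodo-2,6-dimethylhepta-1,5-diene | I/C=C(\C)CCC=C(C)C | intermediate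
16 | 1-[(3R)-5-{[(2E)-3,7-dimethylocta-2,6-dien-1-yl]oxy}-3,7-dihydroxy-2,2-dimethyl-3,4-dihydro-2H-chromen-8-yl]ethan-1-one | CC(=O)c1c(O)cc(OC/C=C(\C)CCC=C(C)C)c2c1OC(C)(C)[C@H](O)C2 | target

Total step count: 9. Longest linear sequence: 7 (steps 1–6, then step 9); steps 7–8 build the side-chain fragment.

Steps most likely to fail

Step 9. The excited photocatalyst may be quenched unproductively by the C7 phenol or its phenolate, or the primary α-aryloxymethyl radical may pick up a hydrogen atom (protodecarboxylation) faster than nickel captures it. The fallback sets out from 10 and drops light and base. The acid is condensed with N-hydroxyphthalimide and DIC (CH2Cl2, rt, no DMAP, so the hindered C3 alcohol is not acylated) to the redox-active ester 1,3-dioxoisoindolin-2-yl 2-{[(3R)-8-acetyl-3,7-dihydroxy-2,2-dimethyl-3,4-dihydro-2H-chromen-5-yl]oxy}acetate F1. F1 is then joined to 15 by nickel-catalysed reductive cross-electrophile coupling (NiBr2·glyme, dtbbpy, Zn, DMA, rt), which forms the same CH2–CH= bond by a thermal radical/nickel cycle and comes back to the route at target 16.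

Step 4. The peri C5 alkoxy group may erode facial selectivity, and the electron-rich benzylic epoxide may open or undergo Meinwald rearrangement under the acidic by-product or on isolation. The fallback sets out from 7 and replaces epoxidation/hydrogenolysis by dihydroxylation/ionic deoxygenation. Sharpless asymmetric dihydroxylation under non-basic conditions (OsO4 cat., (DHQ)2PYR, NMO, acetone/H2O, 0 °C, slow addition of 7) should give the cis-diol methyl 2-{[(3R,4R)-7-acetoxy-8-acetyl-3,4-dihydroxy-2,2-dimethyl-3,4-dihydro-2H-chromen-5-yl]oxy}acetate F2. The PYR ligand class is the one suited to cis-olefins of chromenes; the facial sense is to be confirmed by Mosher analysis, and the pseudo-enantiomeric (DHQD)2PYR is to be used if the opposite face is attacked. Et3SiH/TFA (CH2Cl2, −20 °C) then ionises only the doubly oxygen-stabilised benzylic C4–OH and delivers hydride there, leaving C3 untouched, so the route is rejoined at 9.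

Step 2. A second annulation may occur at the remaining ring position between O5 and the C7 hydroxyl, and the enal may oligomerise at the temperature the deactivated acylphenol needs. The fallback sets out from 3 and builds the pyran by sigmatropic chemistry. Mono-O-alkylation of one of the two equivalent chelated hydroxyls with 3-chloro-3-methylbut-1-yne (K2CO3, KI, CuI cat., acetone, 50 °C) gives the propargyl ether methyl 2-{4-acetyl-3-hydroxy-5-[(2-methylbut-3-yn-2-yl)oxy]phenoxy}acetate F3. Heating F3 (N,N-diethylaniline, 180 °C) triggers aryl propargyl Claisen rearrangement to the only free ortho carbon, then [1,5]-H shift and oxa-6π electrocyclisation. This returns to the route at chromene 6, with the ring oxygen necessarily ortho to the acetyl.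

Further compounds
F1 | step 9 | 1,3-dioxoisoindolin-2-yl 2-{[(3R)-8-acetyl-3,7-dihydroxy-2,2-dimethyl-3,4-dihydro-2H-chromen-5-yl]oxy}acetate | CC(=O)c1c(O)cc(OCC(=O)ON3C(=O)c4ccccc4C3=O)c2c1OC(C)(C)[C@H](O)C2
F2 | step 4 | methyl 2-{[(3R,4R)-7-acetoxy-8-acetyl-3,4-dihydroxy-2,2-dimethyl-3,4-dihydro-2H-chromen-5-yl]oxy}acetate | CC(=O)c1c(OC(C)=O)cc(OCC(=O)OC)c2c1OC(C)(C)[C@H](O)[C@@H]2O
F3 | step 2 | methyl 2-{4-acetyl-3-hydroxy-5-[(2-methylbut-3-yn-2-yl)oxy]phenoxy}acetate | CC(=O)c1c(O)cc(OCC(=O)OC)cc1OC(C)(C)C#C
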